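**Plan**

1. Rings: A is the heptyl-bearing benzo ring, B the pyranone ring (O1, C2, C3, C4, C4a, C8a), C the benzoic acid ring. Retrosynthesis: the C2–OH goes back to a C2–B bond and this to the C2=C3 bond of a per-benzylated 2-benzylchromone, which is cut at C3–C4 and at O1–C8a into a ring A 2-fluorobenzoyl chloride and a ring C 3-methylisocoumarin.
2. Enabling feature: C2 carries a CH2 bonded to ring C, and ring C has its CO2H ortho to that CH2, so C3–C2(O1)–CH2–ring C–CO2H is a latent 3-methylisocoumarin. O1 can ride on C2 as the lactone oxygen, the methyl group (future C3) is the only acidic carbon, and the lactone masks the carboxyl. On ring A, C8a is ortho to the acyl carbon C4, so a fluoride there is open to a six-ring SNAr.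
3. Forward: ring A from 3,5-difluorophenol (benzylation; lithiation/CO2 between the fluorines; one fluoride exchanged for heptyl; acid chloride). Ring C from orsellinic acid (benzylation; lateral acetylation; enol-lactonisation). The halves are then joined and ring B closed in one pot, which turns the isocoumarin skeleton into the chromone skeleton.
4. Stereochemistry: C2, the only stereocenter, is set by ligand-controlled copper-catalysed conjugate borylation of the chromone, carried as a C–B bond, changed to C–OH with retention by an amine oxide, and kept through a final neutral hydrogenolysis of all four benzyl groups.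

Key step: step 8

Remark (assumption): C2 is a cyclic hemiketal, the ring tautomer of an achiral 1,3-diketone. It is assumed that ring–chain exchange is slow without base or strong acid at or below room temperature, so the C2–OH is unveiled late and every later operation is neutral.

**Route**

Step 1
Reactants: 1 3,5-difluorophenol
Product: 2 1-(benzyloxy)-3,5-difluorobenzene
Conditions: BnBr, K2CO3, DMF, rt
Reagents that add atoms: benzyl bromide BrCc1ccccc1
Why: Williamson ether synthesis on the phenoxide; the aryl fluorides are inert under these conditions.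

Step 2
Reactants: 2 1-(benzyloxy)-3,5-difluorobenzene
Product: 4 4-(benzyloxy)-2,6-difluorobenzoic acid, via aryllithium 3 (not isolated)
Conditions: LiN(i-Pr)2, THF, −78 °C; CO2; 1 M HCl
Reagents that add atoms: carbon dioxide O=C=O
Why: Directed ortho-metalation at the most acidic C–H, the one between the two fluorines, with an amide base that spares the benzylic OCH2, followed by carboxylation at −78 °C before LiF can be lost to an aryne.

Step 3
Reactants: 4 4-(benzyloxy)-2,6-difluorobenzoic acid
Product: 5 4-(benzyloxy)-2-fluoro-6-heptylbenzoic acid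
Conditions: n-C7H15MgBr (2.3 equiv), THF, −78 °C → rt; 1 M HCl
Reagents that add atoms: heptylmagnesium bromide CCCCCCC[Mg]Br
Why: Carboxylate-directed nucleophilic aromatic substitution of an ortho-fluoride of an unprotected benzoic acid by a Grignard reagent (addition–elimination through the chelated magnesium carboxylate); the first heptyl group makes ring A more electron-rich and hindered, which should hold the reaction at mono-substitution.

Step 4
Reactants: 5 4-(benzyloxy)-2-fluoro-6-heptylbenzoic acid
Product: 6 4-(benzyloxy)-2-fluoro-6-heptylbenzoyl chloride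
Conditions: (COCl)2, DMF (cat.), CH2Cl2, 0 °C → rt
Reagents that add atoms: oxalyl chloride O=C(Cl)C(=O)Cl
Why: DMF-catalysed (Vilsmeier-type) acid chloride formation, which the benzyl ether and aryl fluoride tolerate.

Step 5
Reactants: 7 orsellinic acid (2,4-dihydroxy-6-methylbenzoic acid)
Product: 8 benzyl 2,4-bis(benzyloxy)-6-methylbenzoate
Conditions: BnBr (3.5 equiv), K2CO3, DMF, rt then 60 °C
Reagents that add atoms: benzyl bromide BrCc1ccccc1
Why: Exhaustive O-benzylation; the carboxylate is alkylated first at rt, which forestalls decarboxylation, and the two phenoxides follow on warming.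

Step 6
Reactants: 8 benzyl 2,4-bis(benzyloxy)-6-methylbenzoate
Product: 10 benzyl 2,4-bis(benzyloxy)-6-(2-oxopropyl)benzoate, via lateral lithio toluate 9 (not isolated)
Conditions: LiN(i-Pr)2 (1.2 equiv), THF, −78 °C; MeC(O)N(OMe)Me; 1 M HCl, 0 °C
Reagents that add atoms: N-methoxy-N-methylacetamide CC(=O)N(C)OC
Why: Lateral lithiation of an ortho-toluate, whose doubly ortho-substituted ester resists self-condensation, and acylation by a Weinreb amide, whose chelated tetrahedral adduct prevents over-addition and proton quench by the product.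

Step 7
Reactants: 10 benzyl 2,4-bis(benzyloxy)-6-(2-oxopropyl)benzoate
Product: 11 6,8-bis(benzyloxy)-3-methyl-1H-isochromen-1-one
Conditions: p-TsOH·H2O (10 mol %), toluene, reflux
Reagents that add atoms: none
Why: Acid-catalysed enol-lactonisation (6-exo-trig attack of the enol oxygen on the ester, loss of benzyl alcohol) to the aromatic 2-benzopyranone; acid is used so that the methyl carbon cannot close onto the ester to a naphthalenediol, as it could under base.

Step 8
Reactants: 11 6,8-bis(benzyloxy)-3-methyl-1H-isochromen-1-one; 6 4-(benzyloxy)-2-fluoro-6-heptylbenzoyl chloride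
Product: 15 benzyl 2,4-bis(benzyloxy)-6-{[7-(benzyloxy)-5-heptyl-4-oxo-4H-chromen-2-yl]methyl}benzoate, via lithiated isocoumarin 12 (not isolated), via acylated isocoumarin 13 (not isolated), via fluoro diketone ester 14 (not isolated)
Conditions: LiN(i-Pr)2 (2.1 equiv), THF, −78 °C; add 6, −78 → 0 °C; then BnOH (5 equiv), KOt-Bu (30 mol %), DMF, 0 → 65 °C; one pot
Reagents that add atoms: benzyl alcohol OCc1ccccc1
Why: Proposed new method: the only acidic C–H of 11 is the 3-methyl group (a vinylogous, toluate-type position; the neighbouring ring carbon is vinylic), so the amide base gives the extended enolate 12, which 6 acylates at the exocyclic carbon to form the C3–C4 bond (13, held as its enolate by the second equivalent of base); benzyl oxide then attacks the enol-lactone carbonyl, which passes the acyl group from the ring oxygen to benzyl alcohol and frees that oxygen, still bonded to C2, as the enolate oxygen of diketone 14. That oxygen displaces the fluoride on C8a, ortho to the C4 ketone, by intramolecular addition–elimination, which forms the O1–C8a bond and closes ring B. The closest known reaction types are the lateral acylation of 6-methyl-2-pyranone and ortho-toluate anions and the one-pot Claisen/SNAr chromone synthesis from 2-fluorobenzoyl chlorides and ketone enolates; what is new is their union through an alkoxide-triggered isocoumarin-to-chromone ring transposition. Ring B closes in a 6-endo-trig mode at the C8a=C4a–C4=O acceptor (Meisenheimer adduct, then loss of fluoride), and no stereocenter is formed. The step needs acylation at the methyl carbon and not at the carbon next to ring C, which the isocoumarin secures because that carbon is sp2 there, and it needs O-arylation to outrun closure of C3 onto the benzyl ester, which the twisted, doubly ortho-substituted benzoate and the six-membered SNAr transition state should favour.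

Step 9
Reactants: 15 benzyl 2,4-bis(benzyloxy)-6-{[7-(benzyloxy)-5-heptyl-4-oxo-4H-chromen-2-yl]methyl}benzoate
Product: 16 benzyl 2,4-bis(benzyloxy)-6-{[(2R)-7-(benzyloxy)-5-heptyl-4-oxo-2-(4,4,5,5-tetramethyl-1,3,2-dioxaborolan-2-yl)-3,4-dihydro-2H-chromen-2-yl]methyl}benzoate
Conditions: B2pin2 (1.5 equiv), Cu(MeCN)4PF6 (10 mol %), QuinoxP* (12 mol %), LiOt-Bu (15 mol %), i-PrOH (2 equiv), THF, 0 °C → rt
Reagents that add atoms: bis(pinacolato)diboron CC1(C)OB(OC1(C)C)B1OC(C)(C)C(C)(C)O1
Why: Proposed new method: a ligated copper boryl, formed from the copper alkoxide and B2pin2, should add boron to C2 of the vinylogous ester in a conjugate sense, and isopropanol protonates the copper enolate before it can expel the aryloxide (retro-oxa-Michael), the C2 face being chosen by the twofold-symmetric bisphosphine (the ligand antipode that leads to 2R is used, its sense to be confirmed by correlation); the closest known reaction type is the copper/bisphosphine-catalysed enantioselective conjugate borylation of β,β-disubstituted cyclic enones, which creates boron-bearing fully substituted centers, here extended to a β-aryloxy enone.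

Step 10
Reactants: 16 the (2R)-boronate
Product: 18 benzyl 2,4-bis(benzyloxy)-6-{[(2R)-7-(benzyloxy)-5-heptyl-2-hydroxy-4-oxo-3,4-dihydro-2H-chromen-2-yl]methyl}benzoate, via borate ester 17 (not isolated)
Conditions: Me3NO (anhydrous, 3 equiv), THF, rt → 40 °C; then pH 7 phosphate buffer, 0 °C
Reagents that add atoms: trimethylamine N-oxide C[N+](C)(C)[O-]
Why: Amine-oxide oxidation of a C–B bond: the N-oxide oxygen adds to boron and C2 migrates from boron to oxygen with retention of configuration, which gives borate 17 and, after neutral hydrolysis, the hemiketal without any strong base that could open ring B.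

Step 11
Reactants: 18 the (2R)-hemiketal tetrabenzyl compound
Product: 19 2,4-dihydroxy-6-{[(2R)-5-heptyl-2,7-dihydroxy-4-oxo-3,4-dihydro-2H-chromen-2-yl]methyl}benzoic acid
Conditions: H2 (1 atm), 10% Pd/C, EtOAc, rt; filtration and evaporation below 25 °C
Reagents that add atoms: none
Why: Catalytic hydrogenolysis of three aryl benzyl ethers and the benzyl ester under neutral conditions; no bond to C2 is touched, so the configuration set in step 9 is kept, and the electron-rich, doubly ortho-substituted C4 ketone should resist reduction.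

**Compound list**

1 | 3,5-difluorophenol | Oc1cc(F)cc(F)c1 | starting material
2 | 1-(benzyloxy)-3,5-difluorobenzene | Fc1cc(F)cc(OCc2ccccc2)c1 | intermediate
3 | [4-(benzyloxy)-2,6-difluorophenyl]lithium | [Li]c1c(F)cc(OCc2ccccc2)cc1F | intermediate (not isolated)
4 | 4-(benzyloxy)-2,6-difluorobenzoic acid | OC(=O)c1c(F)cc(OCc2ccccc2)cc1F | intermediate
5 | 4-(benzyloxy)-2-fluoro-6-heptylbenzoic acid | CCCCCCCc1cc(OCc2ccccc2)cc(F)c1C(=O)O | intermediate
6 | 4-(benzyloxy)-2-fluoro-6-heptylbenzoyl chloride | CCCCCCCc1cc(OCc2ccccc2)cc(F)c1C(=O)Cl | intermediate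
7 | orsellinic acid (2,4-dihydroxy-6-methylbenzoic acid) | Cc1cc(O)cc(O)c1C(=O)O | starting material
8 | benzyl 2,4-bis(benzyloxy)-6-methylbenzoate | Cc1cc(OCc2ccccc2)cc(OCc2ccccc2)c1C(=O)OCc1ccccc1 | intermediate
9 | benzyl 2,4-bis(benzyloxy)-6-(lithiomethyl)benzoate | [Li]Cc1cc(OCc2ccccc2)cc(OCc2ccccc2)c1C(=O)OCc1ccccc1 | intermediate (not isolated)
10 | benzyl 2,4-bis(benzyloxy)-6-(2-oxopropyl)benzoate | CC(=O)Cc1cc(OCc2ccccc2)cc(OCc2ccccc2)c1C(=O)OCc1ccccc1 | intermediate
11 | 6,8-bis(benzyloxy)-3-methyl-1H-isochromen-1-one | Cc1cc2cc(OCc3ccccc3)cc(OCc3ccccc3)c2c(=O)o1 | intermediate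
12 | 6,8-bis(benzyloxy)-3-(lithiomethyl)-1H-isochromen-1-one | [Li]Cc1cc2cc(OCc3ccccc3)cc(OCc3ccccc3)c2c(=O)o1 | intermediate (not isolated)
13 | 6,8-bis(benzyloxy)-3-{2-[4-(benzyloxy)-2-fluoro-6-heptylphenyl]-2-oxoethyl}-1H-isochromen-1-one | CCCCCCCc1cc(OCc2ccccc2)cc(F)c1C(=O)Cc1cc2cc(OCc3ccccc3)cc(OCc3ccccc3)c2c(=O)o1 | intermediate (not isolated)
14 | benzyl 2,4-bis(benzyloxy)-6-{4-[4-(benzyloxy)-2-fluoro-6-heptylphenyl]-2,4-dioxobutyl}benzoate | CCCCCCCc1cc(OCc2ccccc2)cc(F)c1C(=O)CC(=O)Cc1cc(OCc2ccccc2)cc(OCc2ccccc2)c1C(=O)OCc1ccccc1 | intermediate (not isolated)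
15 | benzyl 2,4-bis(benzyloxy)-6-{[7-(benzyloxy)-5-heptyl-4-oxo-4H-chromen-2-yl]methyl}benzoate | CCCCCCCc1cc(OCc2ccccc2)cc2oc(Cc3cc(OCc4ccccc4)cc(OCc4ccccc4)c3C(=O)OCc3ccccc3)cc(=O)c12 | intermediate
16 | benzyl 2,4-bis(benzyloxy)-6-{[(2R)-7-(benzyloxy)-5-heptyl-4-oxo-2-(4,4,5,5-tetramethyl-1,3,2-dioxaborolan-2-yl)-3,4-dihydro-2H-chromen-2-yl]methyl}benzoate | CCCCCCCc1cc(OCc2ccccc2)cc2c1C(=O)C[C@@](B1OC(C)(C)C(C)(C)O1)(Cc1cc(OCc3ccccc3)cc(OCc3ccccc3)c1C(=O)OCc1ccccc1)O2 | intermediate
17 | benzyl 2,4-bis(benzyloxy)-6-{[(2R)-7-(benzyloxy)-5-heptyl-4-oxo-2-[(4,4,5,5-tetramethyl-1,3,2-dioxaborolan-2-yl)oxy]-3,4-dihydro-2H-chromen-2-yl]methyl}benzoate | CCCCCCCc1cc(OCc2ccccc2)cc2c1C(=O)C[C@@](OB1OC(C)(C)C(C)(C)O1)(Cc1cc(OCc3ccccc3)cc(OCc3ccccc3)c1C(=O)OCc1ccccc1)O2 | intermediate (not isolated)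
18 | benzyl 2,4-bis(benzyloxy)-6-{[(2R)-7-(benzyloxy)-5-heptyl-2-hydroxy-4-oxo-3,4-dihydro-2H-chromen-2-yl]methyl}benzoate | CCCCCCCc1cc(OCc2ccccc2)cc2c1C(=O)C[C@@](O)(Cc1cc(OCc3ccccc3)cc(OCc3ccccc3)c1C(=O)OCc1ccccc1)O2 | intermediate
19 | 2,4-dihydroxy-6-{[(2R)-5-heptyl-2,7-dihydroxy-4-oxo-3,4-dihydro-2H-chromen-2-yl]methyl}benzoic acid | CCCCCCCc1cc(O)cc2c1C(=O)C[C@@](O)(Cc1cc(O)cc(O)c1C(=O)O)O2 | target

**Summary**

Total step count: 11. Longest linear sequence: 8 steps (steps 1–4, then 8–11); the ring C branch is steps 5–7.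

Steps most likely to fail:

1. Step 8 (Proposed new method). The lateral anion may add to the lactone of a second molecule or be acylated at the ring carbon next to ring C. After the lactone is opened, the diketonate carbon C3 may close onto the benzyl ester (Dieckmann closure to a naphthalenediol) faster than its oxygen displaces fluoride. The fallback is the known stepwise Claisen condensation followed by SNAr; it sets out from 6 and 8 and comes back to the route at 14 and then 15. Acid chloride 6 and Me2CuLi (Et2O, −78 °C) give 1-[4-(benzyloxy)-2-fluoro-6-heptylphenyl]ethan-1-one F1. Toluate 8 is carboxylated at its methyl group (LiN(i-Pr)2, THF, −78 °C; CO2) to {3,5-bis(benzyloxy)-2-[(benzyloxy)carbonyl]phenyl}acetic acid F2, which carbonyldiimidazole (THF, rt) turns into benzyl 2,4-bis(benzyloxy)-6-[2-(1H-imidazol-1-yl)-2-oxoethyl]benzoate F3. The lithium enolate of F1 (LiN(SiMe3)2, 2.2 equiv, THF, −78 °C) is acylated by F3 to give diketone 14, which is isolated and closed to 15 with K2CO3 in DMF at 80 °C.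

2. Step 9 (Proposed new method). There may be no addition at the hindered, electron-rich C2; the copper enolate may open ring B by loss of the aryloxide, so that C2 re-forms without catalyst control; or facial selectivity may be poor. The fallback uses known chemistry with separation of diastereomers; it sets out from 15 and comes back to the route at 19. Aqueous KOH in dioxane at rt opens ring B of 15 by conjugate addition of hydroxide; after buffering to pH 6 the 2-hydroxyaryl 1,3-diketone closes to racemic benzyl 2,4-bis(benzyloxy)-6-{[7-(benzyloxy)-5-heptyl-2-hydroxy-4-oxo-3,4-dihydro-2H-chromen-2-yl]methyl}benzoate F4. (S)-1-Phenylethanol, pyridinium p-toluenesulfonate (cat.) and 4 Å molecular sieves in CH2Cl2 at 0 °C exchange the hydroxyl for the chiral alkoxy group. This gives the (2R)-2-[(1S)-1-phenylethoxy]chromanone ketal F5 and the (2S)-2-[(1S)-1-phenylethoxy]chromanone ketal F6, which are separated on silica. H2 and Pd/C in EtOAc remove the 1-phenylethyl group of F5 together with the four benzyl groups and give 19. F6 is returned to 15 with p-TsOH in toluene and recycled.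

3. Step 11. The free hemiketal may undergo ring–chain exchange (loss of configuration at C2) or lose water to the chromone, or the C4 ketone may be reduced during hydrogenolysis. The fallback changes the order of unveiling so that the hemiketal appears only in the last operation; it sets out from 16 and comes back to the route at 19. Boronate 16 is hydrogenolysed first (H2, Pd/C, EtOAc, rt) to 2,4-dihydroxy-6-{[(2R)-5-heptyl-7-hydroxy-4-oxo-2-(4,4,5,5-tetramethyl-1,3,2-dioxaborolan-2-yl)-3,4-dihydro-2H-chromen-2-yl]methyl}benzoic acid F7. Its C–B bond is then oxidised with retention by NaBO3·4H2O in THF/pH 7 phosphate buffer at 0 °C to give 19.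

Further compounds
F1 | step 8 | 1-[4-(benzyloxy)-2-fluoro-6-heptylphenyl]ethan-1-one | CCCCCCCc1cc(OCc2ccccc2)cc(F)c1C(C)=O
F2 | step 8 | {3,5-bis(benzyloxy)-2-[(benzyloxy)carbonyl]phenyl}acetic acid | OC(=O)Cc1cc(OCc2ccccc2)cc(OCc2ccccc2)c1C(=O)OCc1ccccc1
F3 | step 8 | benzyl 2,4-bis(benzyloxy)-6-[2-(1H-imidazol-1-yl)-2-oxoethyl]benzoate | O=C(Cc1cc(OCc2ccccc2)cc(OCc2ccccc2)c1C(=O)OCc1ccccc1)n1ccnc1
F4 | step 9 | racemic benzyl 2,4-bis(benzyloxy)-6-{[7-(benzyloxy)-5-heptyl-2-hydroxy-4-oxo-3,4-dihydro-2H-chromen-2-yl]methyl}benzoate | CCCCCCCc1cc(OCc2ccccc2)cc2c1C(=O)CC(O)(Cc1cc(OCc3ccccc3)cc(OCc3ccccc3)c1C(=O)OCc1ccccc1)O2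
F5 | step 9 | benzyl 2,4-bis(benzyloxy)-6-{[(2R)-7-(benzyloxy)-5-heptyl-4-oxo-2-[(1S)-1-phenylethoxy]-3,4-dihydro-2H-chromen-2-yl]methyl}benzoate | CCCCCCCc1cc(OCc2ccccc2)cc2c1C(=O)C[C@@](O[C@@H](C)c1ccccc1)(Cc1cc(OCc3ccccc3)cc(OCc3ccccc3)c1C(=O)OCc1ccccc1)O2
F6 | step 9 | benzyl 2,4-bis(benzyloxy)-6-{[(2S)-7-(benzyloxy)-5-heptyl-4-oxo-2-[(1S)-1-phenylethoxy]-3,4-dihydro-2H-chromen-2-yl]methyl}benzoate | CCCCCCCc1cc(OCc2ccccc2)cc2c1C(=O)C[C@](O[C@@H](C)c1ccccc1)(Cc1cc(OCc3ccccc3)cc(OCc3ccccc3)c1C(=O)OCc1ccccc1)O2
F7 | step 11 | 2,4-dihydroxy-6-{[(2R)-5-heptyl-7-hydroxy-4-oxo-2-(4,4,5,5-tetramethyl-1,3,2-dioxaborolan-2-yl)-3,4-dihydro-2H-chromen-2-yl]methyl}benzoic acid | CCCCCCCc1cc(O)cc2c1C(=O)C[C@@](B1OC(C)(C)C(C)(C)O1)(Cc1cc(O)cc(O)c1C(=O)O)O2
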